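The rate constants are those of an exercise; what happens was integrated by code.

The amounts come first: in this flask the protic impurity is charged mole for mole with the starting complex, and the incoming ligand at 3.00 equivalents.

starting complex 0.080 M (fed, over 1.0 h); incoming ligand 0.240 M; protic impurity 0.0800 M; time 4.0 h; the fed solution adds 0.20 times the starting volume

    starting complex + incoming ligand ⇌ leaving ligand + complex with one exchanged (K1 = 0.12, k1 = 0.0039 M⁻¹ s⁻¹)
    complex with one exchanged + incoming ligand ⇌ leaving ligand + complex with two exchanged (K2 = 0.48, k2 = 0.012 M⁻¹ s⁻¹)
    complex with two exchanged + incoming ligand ⇌ leaving ligand + complex with three exchanged (K3 = 0.85, k3 = 0.0066 M⁻¹ s⁻¹)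
    leaving ligand + incoming ligand ⇌ idle adduct, settled at all times (K4 = 1.3 M⁻¹)
    protic impurity + starting complex → quenched substrate (k5 = 0.0050 M⁻¹ s⁻¹)

- what is said of leaving ligand includes idle adduct
- amounts are per litre of the starting volume; all of the dose is in the solution fed
- run time (flask): 4.0 h

- part of the starting complex that has reacted at 4.0 h
- share of the unused incoming ligand that is free and not bound as idle adduct, at 4.0 h

I followed one molecule. At its first fork the starting complex was exchanged faster than it was quenched, and the impurity attacks starting complex and not the exchanged forms, so I let the exchanges stand at balance and asked what part of its time an unquenched molecule spends as starting complex. With [incoming ligand]/[leaving ligand] first guessed at 3.00, the whole charge of incoming ligand set against one leaving ligand per molecule charged, this gave 31.2%; I called it the exposed share, the active fraction of a dormant–active balance.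

Impurity and unquenched molecules then fell together, one for one, so the reciprocal of the surviving share grew by the exposed share times 4.80, the feed being counted as if the charge had stood there from the start, and that gave an estimate of 40.0% surviving.

The weak link was the guessed ratio. Survivors at that balance carried 1.68 exchanges each, which freed 0.0536 M of leaving ligand per starting litre, so the ratio became 3.48, the exposed share 24.0% and the surviving share 46.5%. Their product is the starting complex left, so I committed to 88.8% reacted. That leaving ligand, diluted to 0.0447 M, gave a free share of 94.5%.

The forecast, which also “treated the exchange steps as pre-equilibrated after the feed”, gave 90% and 94.8%, the first above mine. The flask gave 90.4% and 94.7%.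

Its readings at 4.00 h put the exposed share at 23.8%, beside my 24.0%. Taking away the quenching of starting complex by protic impurity left 47.3% reacted. For that run I reckoned a ratio of 2.00, with every molecule unquenched and one leaving ligand per molecule, then an exposed share of 53.7% and 46.3% reacted. In the neighbour flask charged with 0.096 M of incoming ligand, the end readings give a ratio of 2.22, an exposed share of 48.0% and 85.5% reacted, where that neighbour flask gave 87.0%.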